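Start at the late end: at 20.0 min the violet run still holds 3.8% of its free monomer and the teal run 49.4%, and both have stood flat since their first readings. This stop with free monomer left is what the trade calls dead-end polymerisation, so reckon the stop and not a rate.

in all of them: free monomer 1.1 M; initiator 11 mM

|  | transfer agent | remark | time |
|---|---|---|---|
| violet | 0.017 M | run made earlier |  |
| teal | 0.066 M | run made earlier |  |
| flask | 0.0330 M |  | 15 min |

- violet (time / min: monomer in chains / %, free monomer / %): 1.50: 95.5, 3.5; 5.00: 96.1, 3.6; 8.00: 96.5, 3.9; 12.0: 96.5, 4.1; 20.0: 96.2, 3.8
- teal (time / min: monomer in chains / %, free monomer / %): 1.33: 50.7, 49.3; 2.50: 51.6, 49.2; 5.00: 51.2, 49.3; 10.0: 50.9, 49.1; 20.0: 50.7, 49.4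

(readings scatter by 0.3 percentage points)

- average number of monomer units in a chain (chains begun, living or dead) at 15 min
- part of the free monomer that has reacted at 15 min

- the average divides the monomer in chains by the number of chains begun, living and dead together
- what was read earlier has a scatter of 0.3 percentage points, one standard deviation
- the earlier runs do not show the number of chains; that part of a forecast is a guess

Suppose transfer agent kills growing chains. Then the log of charged over left free monomer, 3.27 for violet and 0.705 for teal, should go inversely with transfer agent. Multiply each by its agent charge and divide by its initiator charge: violet gives 5.05, teal 4.23. The flask's agent lies near the geometric middle of the two charges, so their geometric mean 4.62 puts the flask at 78.6% reacted, taking 15 min as on the plateau.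

The weak link is the agent itself, since a killed chain spends some. Reforge it: subtract the same mean loss from both charges and demand one product, which gives a loss of 3.53 mM. That is half of 7.06 mM of chains, a guess, as no run shows chains.

Call the log times the mean agent, per initiator charged, the reach: 4.01. For the flask, my reckoning commits to 77.6% reacted and an average chain of 121.

The forecast says 78% and 115, on this ground: “More agent means an earlier stop, which suggests the agent kills growing chains rather than restarting them.” Its chain length differs from mine.

The flask gives 77.5% of its free monomer reacted, and its monomer in chains averages 125 units.

    living end + transfer agent → dead chain (kL = 3.90 L mol⁻¹ s⁻¹)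
    free monomer + living end → monomer in chains + living end, rate k2*[living end]*[free monomer] (k = 25.0 L mol⁻¹ s⁻¹)
    initiator → spent initiator (k = 0.270 s⁻¹)
    free monomer + initiator → living end + monomer in chains (k = 0.450 L mol⁻¹ s⁻¹)

At 15.0 min the flask holds 0.00683 M of dead chain beside 0.00417 M of spent initiator. Its own plateau returns a reach of 4.00. Carry the reach to the neighbour flask charged with 0.0027 M of initiator, scaling the agent loss with the initiator charge: it foretells 28.6% reacted. That neighbour flask gives 29.3%.

The earlier runs and the new flask are simulated for substances that don't exist.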